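A flat curve tempts one to call a reaction finished, but flatness does not show which charge stopped it.

| flask | substrate | reagent | capture agent | free catalyst | temperature | remark | time |
|---|---|---|---|---|---|---|---|
| north-east | 0.25 M | 1.2 equiv | 0.025 M | 1 mol% | 70 °C | the very flask that is asked about, followed so far |  |
| south-west | 0.25 M | 1.2 equiv | 0.025 M | 1 mol% | 76 °C | run made earlier |  |
| flask | 0.25 M | 1.20 equiv | 0.0250 M | 1 mol% | 70 °C |  | 8.0 d |

| run | time / h | target / % |
|---|---|---|
| north-east | 15.0 | 41.4 |
| north-east | 50.0 | 71.1 |
| north-east | 96.0 | 78.9 |
| north-east | 144 | 79.8 |
| north-east | 192 | 80.8 |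
| south-west | 15.0 | 57.9 |
| south-west | 50.0 | 83.1 |
| south-west | 96.0 | 87.9 |
| south-west | 144 | 87.8 |
| south-west | 192 | 87.8 |

(standard deviation of a reading: 0.5 percentage points)
- removed target is counted in
- additions bring no volume worth counting
- red: at 8.0 d raise the temperature by 20 K, then wait 15 d
- ochre: at 8.0 d add free catalyst, 100 % of the amount charged, then wait 15 d
- grey: change nothing and wait 15 d more
- amber: at 8.0 d add reagent, 100 % of the amount charged, then wait 15 d
- violet: at 8.0 d take out 90 % of the target then present, then wait 15 d
* target, in percent of the substrate first charged, at 8.0 d
* the option that brings most further target ("none" if no option brings more than 2 percentage points) (red / ochre / grey / amber / violet / none)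
* target present, with what was taken out counted in, in percent of the substrate first charged, after ochre
* target present, with what was taken out counted in, in percent of the substrate first charged, after violet

1. The late end. The north-east flask reads 80.8 % at 192 h, the asked time, so that reading is the estimate for "now". By that reading about a third of the reagent remains, so the stall is not a reagent shortage. Take the natural logarithm of charged over remaining substrate at the stall: L = 1.65, the reach of a catalyst charge. The south-west run, hotter, has a reach of 2.10.

2. The early end. At 15.0 h the north-east flask has covered 0.534 of L. Suppose the reaction is pseudo-first-order in substrate and the working catalyst decays exponentially with loss constant kd. Joining both ends gives kd = 0.0261 h⁻¹. This predicts 70.0 % at 50.0 h, against 71.1 % read.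

3. At the asked time. The working share is reckoned at 0.668 %, so the remaining reach is 0.0110. Waiting adds about 0.21 percentage points, less than the margin. Violet therefore stands near 81.0 %, and red and amber act on the same small share.

4. Ochre. A fresh charge with the same reach leaves the remaining substrate multiplied by the exponential of minus L, giving 96.3 %.

5. The weak link. The second charge meets capture agent already used. If each catalyst takes one capture agent, the first charge used 10.0 % of it. Then kd falls in step, L becomes 1.83, and ochre gives 96.9 %.

The forecast gives 80.4 %, ochre, 96.5 % for ochre and 80.6 % for violet, holding that “the catalyst is essentially gone”. The reckoning above also picks ochre, and its ochre figure is higher.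

The flask gives 81.3 %. Ochre brings 17 points and reaches 98.5 %; violet reaches 81.6 %.

    catalyst intermediate C ⇌ free catalyst + target (K = 6.00 M, k = 95.0 h⁻¹, Ea = 98.0 kJ mol⁻¹, ΔH = −11.0 kJ mol⁻¹)
    substrate + catalyst intermediate B → catalyst intermediate C (k = 527 M⁻¹ h⁻¹, Ea = 63.0 kJ mol⁻¹)
    catalyst intermediate C + capture agent → trapped intermediate (k = 29.9 M⁻¹ h⁻¹, Ea = 61.0 kJ mol⁻¹)
    catalyst intermediate A → catalyst intermediate B (k = 134 h⁻¹, Ea = 93.0 kJ mol⁻¹)
    reagent + free catalyst ⇌ catalyst intermediate A (K = 34.2 M⁻¹, k = 17.0 M⁻¹ h⁻¹, Ea = 80.0 kJ mol⁻¹, ΔH = 4.00 kJ mol⁻¹)
    (constants at 70 °C)

At the asked time the trapped intermediate holds 99.7 % of the catalyst, while 18 % of the substrate and 31 % of the reagent remain. Read from these results, the flask's first charge has a reach of 1.67, and ochre's charge travels 2.52, farther. A neighbouring flask, otherwise the same, is charged with 0.25 mol% of free catalyst, a quarter of the loading here, so the same scaling gives a reach of 0.419 and 34.2 % target. That neighbouring flask gives 28.4 %, with 71.4 % of its substrate left.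

The numbers in the tables are calculated on assumed constants, noise included.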